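## Retrosynthetic overview

1. Target **18** (cyclohepta[b]furan numbering, O1 to C8a) ⇐ cyclohept-2-enone **14** with a phosphonoacetate on the C8a oxygen. Intramolecular Michael addition and Horner–Wadsworth–Emmons olefination close the α-methylene lactone last.
2. **14** ⇐ 8-oxabicyclo[3.2.1]octan-3-one **13** by β-elimination of the oxygen bridge; the bridge oxygen stays on C7 as the tertiary hydroxyl.
3. The trans C8a/C8 diol of **9** ⇐ bridge vinyl bromide **7** by exo ketohydroxylation and hydroxyl-directed reduction.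
4. **7** ⇐ key (4+3) cycloaddition of the methyl-substituted oxyallyl (α-keto) cation from **5** with bromofuryl carbinol **4**, forming C3a–C4 and C6–C7. The seven-membered ring is made first, as the oxygen-bridged bicycle.
5. **4** ⇐ 3-bromofuran + crotonaldehyde, resolved enzymatically.

Assumption: facial delivery in step 3 follows the zinc-alkoxide/allylic-strain model given there, so the (R)-carbinol leads to the natural series; if it proves the reverse, the (S)-acetate left over from step 2 is carried through instead.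

## Route

Step 1
Reactants: 1 3-bromofuran; 2 (2E)-but-2-enal
Product: 3 rac-(2E)-1-(3-bromofuran-2-yl)but-2-en-1-yl acetate
Conditions: LiN(iPr)2, THF, −78 °C; then 2; then Ac2O, −78 → 0 °C
Reagents that add atoms: acetic anhydride, CC(=O)OC(C)=O
Why: Directed lithiation and 1,2-addition: the amide base removes the C2 proton of 3-bromofuran (no halogen–lithium exchange), the furyllithium adds to the aldehyde carbon of the enal, and the alkoxide is trapped as the acetate, the carbinol centre being racemic at this stage.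

Step 2
Reactants: 3 rac-(2E)-1-(3-bromofuran-2-yl)but-2-en-1-yl acetate
Product: 4 (1R,2E)-1-(3-bromofuran-2-yl)but-2-en-1-ol
Conditions: immobilised Burkholderia cepacia lipase, n-BuOH, MTBE, 30 °C, stopped near 45% conversion
Reagents that add atoms: none
Why: Enzymatic kinetic resolution by transesterification: the lipase deacylates the (R)-acetate faster (large bromofuryl, medium propenyl, Kazlauskas rule), so the (R)-alcohol is released and separated from the unreacted (S)-acetate.

Step 3
Reactants: 4 (1R,2E)-1-(3-bromofuran-2-yl)but-2-en-1-ol; 5 1,3-dibromobutan-2-one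
Product: 6 (1R,2R,5R)-7-bromo-1-[(1R,2E)-1-hydroxybut-2-en-1-yl]-2-methyl-8-oxabicyclo[3.2.1]oct-6-en-3-one
Conditions: Et2Zn (2.5 equiv), THF, 0 °C → rt
Reagents that add atoms: none
Why: Zinc-alkoxide-directed oxyallyl cation (4+3) cycloaddition (Hoffmann–Noyori type): the zinc oxyallyl cation, whose ketone α-carbons are electrophilic instead of nucleophilic, bonds through its CH2 end to the free and more nucleophilic furan C5 and through its CH(CH3) end to C2, while allylic strain against the 3-bromine holds the carbinol C–H in the furan plane so that the zinc alkoxide delivers the cation to its own face, and the chelated extended transition state of the Z-configured cation places the methyl cis to the oxygen bridge, which sets C7, C6 and the bridgehead C3a of the target in one step.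

Step 4
Reactants: 6 (1R,2R,5R)-7-bromo-1-[(1R,2E)-1-hydroxybut-2-en-1-yl]-2-methyl-8-oxabicyclo[3.2.1]oct-6-en-3-one
Product: 7 (1R,2R,5R)-7-bromo-1-[(2E)-but-2-enoyl]-2-methyl-8-oxabicyclo[3.2.1]oct-6-en-3-one
Conditions: Dess–Martin periodinane, CH2Cl2, rt
Reagents that add atoms: none
Why: Dess–Martin oxidation of the secondary allylic alcohol gives the enone without touching a ring stereocentre and leaves the side-chain alkene electron-poor, so that it does not compete in the next oxidation.

Step 5
Reactants: 7 (1R,2R,5R)-7-bromo-1-[(2E)-but-2-enoyl]-2-methyl-8-oxabicyclo[3.2.1]oct-6-en-3-one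
Product: 8 (1R,4R,5R,7R)-5-[(2E)-but-2-enoyl]-7-hydroxy-4-methyl-8-oxabicyclo[3.2.1]octane-3,6-dione
Conditions: OsO4 (5 mol %), N-methylmorpholine N-oxide, citric acid, t-BuOH/H2O, rt
Reagents that add atoms: N-methylmorpholine N-oxide, C[N+]1([O-])CCOCC1; water, O
Why: Upjohn-type dihydroxylation of a vinyl halide (ketohydroxylation): OsO4 adds to the strained bridge alkene from the exo face, the side of the oxygen bridge, and the geminal bromohydrin loses HBr, so the future C8a carries a hydroxyl cis to the bridge oxygen and the future C8 becomes a ketone.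

Step 6
Reactants: 8 (1R,4R,5R,7R)-5-[(2E)-but-2-enoyl]-7-hydroxy-4-methyl-8-oxabicyclo[3.2.1]octane-3,6-dione
Product: 9 (1S,2R,5R,6S,7S)-1-[(2E)-but-2-enoyl]-6,7-dihydroxy-2-methyl-8-oxabicyclo[3.2.1]octan-3-one
Conditions: Me4NBH(OAc)3, MeCN/AcOH, −30 °C
Reagents that add atoms: none
Why: Hydroxyl-directed triacetoxyborohydride reduction (Saksena–Evans type): the exo hydroxyl binds boron and delivers hydride to the adjacent strained ketone from the exo face, giving the endo C8 alcohol trans to both the C8a oxygen and the bridge oxygen, while the ring ketone and the enone, which have no hydroxyl positioned for delivery, are left.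

Step 7
Reactants: 9 (1S,2R,5R,6S,7S)-1-[(2E)-but-2-enoyl]-6,7-dihydroxy-2-methyl-8-oxabicyclo[3.2.1]octan-3-one; 10 2-(diethoxyphosphoryl)acetic acid
Product: 11 (1S,2R,5R,6S,7S)-1-[(2E)-but-2-enoyl]-7-hydroxy-2-methyl-3-oxo-8-oxabicyclo[3.2.1]octan-6-yl 2-(diethoxyphosphoryl)acetate
Conditions: DCC (1.05 equiv), DMAP (cat.), CH2Cl2, 0 °C
Reagents that add atoms: none
Why: Steglich esterification: the exo hydroxyl is far more accessible than the endo hydroxyl next to the quaternary bridgehead, so one equivalent of acid acylates it selectively and no stereocentre changes.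

Step 8
Reactants: 11 (1S,2R,5R,6S,7S)-1-[(2E)-but-2-enoyl]-7-hydroxy-2-methyl-3-oxo-8-oxabicyclo[3.2.1]octan-6-yl 2-(diethoxyphosphoryl)acetate; 12 3-methylbutanoic anhydride
Product: 13 (1S,2R,5R,6R,7S)-1-[(2E)-but-2-enoyl]-6-{[2-(diethoxyphosphoryl)acetyl]oxy}-2-methyl-3-oxo-8-oxabicyclo[3.2.1]octan-7-yl 3-methylbutanoate
Conditions: DMAP, Et3N, CH2Cl2, rt
Reagents that add atoms: none
Why: DMAP-catalysed acylation of the one remaining, hindered secondary alcohol installs the 3-methylbutanoate with retention at C8, the future tertiary hydroxyl still being masked as the bridging ether.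

Step 9
Reactants: 13 (1S,2R,5R,6R,7S)-1-[(2E)-but-2-enoyl]-6-{[2-(diethoxyphosphoryl)acetyl]oxy}-2-methyl-3-oxo-8-oxabicyclo[3.2.1]octan-7-yl 3-methylbutanoate
Product: 14 (1R,5R,6S,7S)-6-[(2E)-but-2-enoyl]-5-methyl-7-[(3-methylbutanoyl)oxy]-4-oxo-6-[(trimethylsilyl)oxy]cyclohept-2-en-1-yl 2-(diethoxyphosphoryl)acetate
Conditions: Me3SiOTf (3 equiv), Et3N (4 equiv), CH2Cl2, −78 → 0 °C
Reagents that add atoms: trimethylsilyl trifluoromethanesulfonate, C[Si](C)(C)OS(=O)(=O)C(F)(F)F
Why: Silyl-triflate-mediated β-elimination (E1cB-type opening of an oxygen-bridged ketone): soft enolisation goes toward the CH2, whose axial hydrogen is aligned, and not toward the methyl-bearing carbon, whose hydrogen is equatorial, and the silyl enol ether expels the silylated bridge oxygen to give the cyclohept-2-enone with that oxygen retained on C7 as its silyl ether, no stereocentre being altered.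

Step 10
Reactants: 14 (1R,5R,6S,7S)-6-[(2E)-but-2-enoyl]-5-methyl-7-[(3-methylbutanoyl)oxy]-4-oxo-6-[(trimethylsilyl)oxy]cyclohept-2-en-1-yl 2-(diethoxyphosphoryl)acetate; 15 formaldehyde
Product: 18 (3aS,6R,7S,8S,8aR)-7-[(2E)-but-2-enoyl]-7-hydroxy-6-methyl-3-methylidene-2,5-dioxooctahydro-2H-cyclohepta[b]furan-8-yl 3-methylbutanoate, via phosphono lactone 16 (not isolated), via silyl ether 17 (not isolated)
Conditions: DBU, LiCl, MeCN, 0 °C; 37% aq. HCHO, rt; then 0.5 M HCl, THF, 0 °C
Reagents that add atoms: none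
Why: Intramolecular Michael addition followed by Horner–Wadsworth–Emmons olefination: the phosphonoacetate carbanion tethered to the C8a oxygen can reach the enone β-carbon C3a only from the face of that oxygen, which sets the cis ring fusion, the resulting α-phosphono lactone olefinates formaldehyde to the α-methylene lactone, and dilute acid removes the tertiary silyl ether.

## Compound list

1 | 3-bromofuran | Brc1ccoc1 | starting material
2 | (2E)-but-2-enal | C/C=C/C=O | starting material
3 | rac-(2E)-1-(3-bromofuran-2-yl)but-2-en-1-yl acetate | C/C=C/C(OC(C)=O)c1occc1Br | intermediate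
4 | (1R,2E)-1-(3-bromofuran-2-yl)but-2-en-1-ol | C/C=C/[C@@H](O)c1occc1Br | intermediate
5 | 1,3-dibromobutan-2-one | CC(Br)C(=O)CBr | starting material
6 | (1R,2R,5R)-7-bromo-1-[(1R,2E)-1-hydroxybut-2-en-1-yl]-2-methyl-8-oxabicyclo[3.2.1]oct-6-en-3-one (methyl cis to the oxygen bridge) | C/C=C/[C@@H](O)[C@]12O[C@H](CC(=O)[C@@H]1C)C=C2Br | intermediate
7 | (1R,2R,5R)-7-bromo-1-[(2E)-but-2-enoyl]-2-methyl-8-oxabicyclo[3.2.1]oct-6-en-3-one | C/C=C/C(=O)[C@]12O[C@H](CC(=O)[C@@H]1C)C=C2Br | intermediate
8 | (1R,4R,5R,7R)-5-[(2E)-but-2-enoyl]-7-hydroxy-4-methyl-8-oxabicyclo[3.2.1]octane-3,6-dione (hydroxyl exo) | C/C=C/C(=O)[C@]12O[C@H](CC(=O)[C@@H]1C)[C@@H](O)C2=O | intermediate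
9 | (1S,2R,5R,6S,7S)-1-[(2E)-but-2-enoyl]-6,7-dihydroxy-2-methyl-8-oxabicyclo[3.2.1]octan-3-one (6-OH exo, 7-OH endo) | C/C=C/C(=O)[C@]12O[C@H](CC(=O)[C@@H]1C)[C@@H](O)[C@@H]2O | intermediate
10 | 2-(diethoxyphosphoryl)acetic acid | CCOP(=O)(OCC)CC(=O)O | starting material
11 | (1S,2R,5R,6S,7S)-1-[(2E)-but-2-enoyl]-7-hydroxy-2-methyl-3-oxo-8-oxabicyclo[3.2.1]octan-6-yl 2-(diethoxyphosphoryl)acetate | C/C=C/C(=O)[C@]12O[C@H](CC(=O)[C@@H]1C)[C@@H](OC(=O)CP(=O)(OCC)OCC)[C@@H]2O | intermediate
12 | 3-methylbutanoic anhydride | CC(C)CC(=O)OC(=O)CC(C)C | starting material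
13 | (1S,2R,5R,6R,7S)-1-[(2E)-but-2-enoyl]-6-{[2-(diethoxyphosphoryl)acetyl]oxy}-2-methyl-3-oxo-8-oxabicyclo[3.2.1]octan-7-yl 3-methylbutanoate | C/C=C/C(=O)[C@]12O[C@H](CC(=O)[C@@H]1C)[C@@H](OC(=O)CP(=O)(OCC)OCC)[C@@H]2OC(=O)CC(C)C | intermediate
14 | (1R,5R,6S,7S)-6-[(2E)-but-2-enoyl]-5-methyl-7-[(3-methylbutanoyl)oxy]-4-oxo-6-[(trimethylsilyl)oxy]cyclohept-2-en-1-yl 2-(diethoxyphosphoryl)acetate | CCOP(=O)(OCC)CC(=O)O[C@@H]1C=CC(=O)[C@H](C)[C@@](O[Si](C)(C)C)(C(=O)/C=C/C)[C@H]1OC(=O)CC(C)C | intermediate
15 | formaldehyde | C=O | starting material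
16 | diethyl [(3aR,6R,7S,8S,8aR)-7-[(2E)-but-2-enoyl]-6-methyl-8-[(3-methylbutanoyl)oxy]-2,5-dioxo-7-[(trimethylsilyl)oxy]octahydro-2H-cyclohepta[b]furan-3-yl]phosphonate (cis-fused lactone, both C3 epimers) | CCOP(=O)(OCC)C1C(=O)O[C@@H]2[C@H]1CC(=O)[C@H](C)[C@@](O[Si](C)(C)C)(C(=O)/C=C/C)[C@H]2OC(=O)CC(C)C | intermediate
17 | (3aS,6R,7S,8S,8aR)-7-[(2E)-but-2-enoyl]-6-methyl-3-methylidene-2,5-dioxo-7-[(trimethylsilyl)oxy]octahydro-2H-cyclohepta[b]furan-8-yl 3-methylbutanoate | C=C1C(=O)O[C@@H]2[C@H]1CC(=O)[C@H](C)[C@@](O[Si](C)(C)C)(C(=O)/C=C/C)[C@H]2OC(=O)CC(C)C | intermediate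
18 | (3aS,6R,7S,8S,8aR)-7-[(2E)-but-2-enoyl]-7-hydroxy-6-methyl-3-methylidene-2,5-dioxooctahydro-2H-cyclohepta[b]furan-8-yl 3-methylbutanoate (CNP0283951.1) | C=C1C(=O)O[C@@H]2[C@H]1CC(=O)[C@H](C)[C@@](O)(C(=O)/C=C/C)[C@H]2OC(=O)CC(C)C | target

## Step count and weak points

Total steps: 10. Longest linear sequence: 10 steps (1 → 18); every other input is commercial.

The three steps most likely to fail:

**Step 3 (the cycloaddition).** The methyl-bearing terminus has to bond to the hindered C2 of a bromine-deactivated furan, on the right face, and simple Friedel–Crafts alkylation at C5 competes. The regiochemistry and the axial methyl are predictions from the stepwise-attack and chelation models, not from a direct precedent with this cation. If the methyl came out equatorial, C6 is α to the ketone and could be equilibrated after ring opening. Fallback, from 4 back to 6: silylate 4 (t-BuMe2SiCl, imidazole) to the tert-butyldimethylsilyl ether F1. Run the cycloaddition in the undirected, stepwise ionic mode with the sodium oxyallyl cation from 3-chlorobutan-2-one (NaOCH2CF3 in CF3CH2OH). Separate the silyl-protected cycloadduct F2 from its regio- and face isomers by chromatography, and remove silicon with Bu4NF to rejoin the route at 6.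

**Step 5 (osmylation of the vinyl bromide).** The bromoalkene is electron-poor, and the product is a 2,2-disubstituted 1,3-diketone that can undergo retro-Claisen cleavage. Fallback, from 7 back to 8: Miyaura borylation (B2pin2, PdCl2(dppf), KOAc, dioxane, 80 °C) gives the alkenyl boronate F3. Dimethyldioxirane epoxidises it from the exo face to the epoxy boronate F4. NaBO3·4H2O then oxidises the C–B bond with retention, and the resulting hydroxy epoxide opens to 8 with the exo hydroxyl unchanged.

**Step 9 (opening of the oxygen bridge).** Enolisation could go toward the methyl-bearing carbon and expel the tertiary oxygen instead, and the substrate carries several other silylatable sites. Fallback, from 13 directly to 18: treat 13 with LiN(SiMe3)2 (2.2 equiv, THF, −78 → −20 °C). The phosphonoacetate and then the ketone CH2 are deprotonated, the lithium enolate opens the bridge by E1cB, and the phosphonate anion adds at once to the new enone to give the hydroxy phosphono lactone F5. K2CO3 and aqueous HCHO then convert F5 into 18 without any silyl group.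

Further compounds
F1 | step 3 | tert-butyl{[(1R,2E)-1-(3-bromofuran-2-yl)but-2-en-1-yl]oxy}dimethylsilane | C/C=C/[C@@H](O[Si](C)(C)C(C)(C)C)c1occc1Br
F2 | step 3 | tert-butyldimethylsilyl ether of 6 | C/C=C/[C@@H](O[Si](C)(C)C(C)(C)C)[C@]12O[C@H](CC(=O)[C@@H]1C)C=C2Br
F3 | step 5 | 7-(4,4,5,5-tetramethyl-1,3,2-dioxaborolan-2-yl) analogue of 7 (boron in place of bromine) | C/C=C/C(=O)[C@]12O[C@H](CC(=O)[C@@H]1C)C=C2B1OC(C)(C)C(C)(C)O1
F4 | step 5 | exo-6,7-epoxide of F3 | C/C=C/C(=O)[C@]12O[C@H](CC(=O)[C@@H]1C)[C@H]3O[C@@]23B4OC(C)(C)C(C)(C)O4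
F5 | step 9 | 7-hydroxy (silyl-free) analogue of 16 | CCOP(=O)(OCC)C1C(=O)O[C@@H]2[C@H]1CC(=O)[C@H](C)[C@@](O)(C(=O)/C=C/C)[C@H]2OC(=O)CC(C)C
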